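**Plan**
1. Retrosynthesis (gibberellane numbering): C13–C16 (ring D) is cut first, then the two C–O bonds of the 2,3-diol, C3–C4 (ring A), C4–C5 together with the lactone acyl–O bond, C10–C1, C5–C6 (ring B) and C8–C15.
2. Forward: ring C comes from 2-bromo-5-methoxybenzoic acid by Birch reduction–alkylation; ring B closes by acyl substitution at the amide carbon; the γ-lactone (Michael addition) and ring A (aldol) are built on a C10 ketone; ring D closes last.
3. Enabling feature: C13 is a bridgehead tertiary carbinol bonded directly to C16, the carbon of the exocyclic C16=C17 methylene, and C16 is tied through C15 to quaternary C8, which lies 1,3 to C13 across C14 in ring C. A C13 ketone plus a C8 propargyl group is therefore one C–C bond short of rings C/D.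
4. Stereochemistry: C8 from the (S)-2-(methoxymethyl)pyrrolidine amide; C9 by equilibration to the cis B/C fusion; C10 by convex-face addition; C5 by the lactone tether; C6 by equilibration; C4 by the bridged ring; C2/C3 by exo-face osmylation; C13 by the propargyl tether.
5. The C8-propargyl cis-hydrindan-13-one unit is cyclised only after rings A–C, the lactone and the diol are in place, so no acid or osmium reagent meets the 13-hydroxy-16-methylene array.

Key step: step 20

Remark: gibberellane numbering is used for all intermediates; β is the face of the C2/C3 hydroxyls of the target. The target is referred to below as the target gibberellin (2β,3β,13-trihydroxy-20-norgibberell-16-ene-7,19-dioic acid 19,10-lactone).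
Assumption: the enolate of the 2-alkyl-5-methoxybenzamide of (S)-2-(methoxymethyl)pyrrolidine is taken to be alkylated on the face that gives (S)-C8 as drawn; were the sense opposite, the (R)-amine would be used with no other change.

**Step 1**
Reactants: 1 2-bromo-5-methoxybenzoic acid; 2 (S)-2-(methoxymethyl)pyrrolidine
Product: 4 (S)-1-(2-bromo-5-methoxybenzoyl)-2-(methoxymethyl)pyrrolidine, via acid chloride 3 (not isolated)
Conditions: (COCl)2, DMF (cat.), CH2Cl2, 0 °C to rt; then 2, Et3N, CH2Cl2, 0 °C
Reagents that add atoms: none
Why: N-acylation of the secondary amine by the acid chloride (Schotten–Baumann-type amide formation) should leave the pyrrolidine stereocentre untouched.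

**Step 2**
Reactants: 4; 5 ethylene oxide
Product: 7 (S)-1-[2-(2-hydroxyethyl)-5-methoxybenzoyl]-2-(methoxymethyl)pyrrolidine, via arylmagnesium chloride 6 (not isolated)
Conditions: i-PrMgCl·LiCl, THF, −15 °C to rt; then CuI (10 mol %), 5, −30 to 0 °C
Reagents that add atoms: none
Why: bromine–magnesium exchange assisted by the ortho amide, then copper-catalysed epoxide opening by the aryl Grignard reagent, should give the 2-arylethanol that supplies C10 and C5.

**Step 3**
Reactants: 7; 8 3-bromo-1-(trimethylsilyl)prop-1-yne
Product: 10 amide of 2 with (1S)-2-(2-hydroxyethyl)-5-methoxy-1-[3-(trimethylsilyl)prop-2-ynyl]cyclohexa-2,5-diene-1-carboxylic acid, via dilithium enolate 9 (not isolated)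
Conditions: Li, NH3–THF, −78 °C (no added alcohol); piperylene; then 8, −78 °C
Reagents that add atoms: none
Why: in this Birch reduction–alkylation of a chiral 2-alkylbenzamide the side-chain hydroxyl supplies the one proton (at C12), and the amide enolate, its faces differentiated by the methoxymethylpyrrolidine, is alkylated at C8 by the propargylic bromide to set the quaternary stereocentre in the sense assumed above, the lithium alkoxide being inert at −78 °C.

**Step 4**
Reactants: 10
Product: 11 the 2-(2-iodoethyl) analogue of 10 (C8 unchanged)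
Conditions: I2, PPh3, imidazole, CH2Cl2, 0 °C
Reagents that add atoms: iodine, II
Why: the Appel-type iodination of a primary alcohol is buffered by imidazole and should spare the methyl enol ether.

**Step 5**
Reactants: 11
Product: 13 6-methoxy-7a-[3-(trimethylsilyl)prop-2-ynyl]-2,3,5,7a-tetrahydro-1H-inden-1-one (C6 ketone; C9=C11 and C13=C14 double bonds; C8 as in 10), via alkyllithium 12 (not isolated)
Conditions: t-BuLi (2.1 equiv), Et2O–pentane, −78 to −20 °C; then H2O
Reagents that add atoms: none
Why: iodine–lithium exchange gives a primary alkyllithium that adds 5-exo-trig to the tertiary amide carbonyl (Parham-type cyclisation, intramolecular acyl substitution), and the tetrahedral adduct releases the ketone and amine 2 on work-up, so ring B closes and the auxiliary leaves in one operation.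

**Step 6**
Reactants: 13
Product: 15 enol triflate of 13 (C5=C6, triflate on C6), via potassium enolate 14 (not isolated)
Conditions: KN(SiMe3)2, THF, −78 °C; then PhNTf2, −78 to 0 °C
Reagents that add atoms: N-phenylbis(trifluoromethanesulfonimide), O=S(=O)(N(c1ccccc1)S(=O)(=O)C(F)(F)F)C(F)(F)F
Why: the ketone can enolise only towards C5 because C8 is quaternary, and O-sulfonylation of the potassium enolate gives the enol triflate.

**Step 7**
Reactants: 15
Product: 16 methyl ester with CO2Me on C6 of the 5,9(11),13-triene (13-methoxy)
Conditions: Pd(OAc)2 (5 mol %), PPh3, CO (1 atm), MeOH, Et3N, DMF, 50 °C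
Reagents that add atoms: carbon monoxide, [C-]#[O+]; methanol, CO
Why: palladium-catalysed methoxycarbonylation of an enol triflate (oxidative addition to zerovalent palladium, CO insertion, methanolysis) should introduce C7 as the conjugated ester.

**Step 8**
Reactants: 16
Product: 18 cis-fused enone (13-oxo, C11=C12, H9 β and syn to the propargyl arm, C5=C6 ester), via unconjugated enone 17 (not isolated)
Conditions: 1 M HCl, THF, 0 °C to rt; then DBU (0.2 equiv), CH2Cl2, rt
Reagents that add atoms: water, O
Why: enol ether hydrolysis unveils the C13 ketone and base-mediated conjugation through the dienolate moves C9=C11 to C11=C12, the reversible γ-protonation at C9 being expected to give the more stable cis ring fusion.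

**Step 9**
Reactants: 18
Product: 19 13-ketone with saturated ring C (H9 β, C5=C6 ester)
Conditions: K[(s-Bu)3BH] (1.05 equiv), THF, −78 °C
Reagents that add atoms: none
Why: a bulky trialkylborohydride reduces a β-unsubstituted cyclohexenone in the 1,4 sense, while the trisubstituted unsaturated ester and the silyl alkyne are much less electrophilic.

**Step 10**
Reactants: 19
Product: 20 13,13-ethylenedioxy ketal of 19
Conditions: HOCH2CH2OH, PPTS (cat.), benzene, reflux (Dean–Stark)
Reagents that add atoms: ethylene glycol, OCCO
Why: acid-catalysed ketalisation of the only ketone protects C13 through the organometallic and basic steps that follow.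

**Step 11**
Reactants: 20
Product: 21 10-oxo-5-ene 7-methyl ester (4-oxocyclopent-1-ene-1-carboxylate ring B, 13-ketal, H9 β)
Conditions: CrO3, 3,5-dimethylpyrazole, CH2Cl2, −20 °C
Reagents that add atoms: chromium trioxide, O=[Cr](=O)=O
Why: allylic oxidation can occur only at C10, the single allylic CH2 of the C5=C6 bond (C8 is quaternary), and C9, now α to the ketone, can equilibrate and should stay cis-fused.

**Step 12**
Reactants: 21; 22 but-3-enylmagnesium bromide
Product: 23 tertiary alcohol (10α-OH, 10β-but-3-enyl)
Conditions: CeCl3, 22, THF, −78 °C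
Reagents that add atoms: none
Why: the organocerium reagent adds 1,2 to the enolisable enone without touching the ester, and approach from the convex β-face, anti to the C9–C11 bond of the cis-fused bicycle, should place C1 β and the C10 oxygen α.

**Step 13**
Reactants: 23; 24 propanoic anhydride
Product: 25 10α-propanoate of 23
Conditions: 24, DMAP, Et3N, CH2Cl2, 40 °C
Reagents that add atoms: none
Why: DMAP-catalysed (Steglich-type) acylation esterifies the tertiary alcohol, whose ionisation is disfavoured by the electron-poor alkene.

**Step 14**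
Reactants: 25
Product: 27 γ-lactone (C19 to O10; H5 β; 6β-CO2Me; C4–H with exo methyl; 10β-but-3-enyl; terminal alkyne; 13-ketal), via silyl alkyne lactone 26 (not isolated)
Conditions: KN(SiMe3)2, THF, −78 to −20 °C; then MeOH, rt
Reagents that add atoms: none
Why: intramolecular Michael addition of the propanoate enolate to C5 (5-exo-trig) forms C4–C5 and the γ-lactone with H5 β enforced by the tether from the 10α-oxygen, after which the methoxide formed on quenching equilibrates C6 to the ester trans to C4 and cleaves the alkynyl silane.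

**Step 15**
Reactants: 27
Product: 28 C3 aldehyde (10β-CH2CH2CHO; otherwise as 27)
Conditions: O3 (1 equiv), CH2Cl2–MeOH, NaHCO3, −78 °C; then Me2S
Reagents that add atoms: ozone, [O-][O+]=O
Why: ozonolysis with reductive work-up cleaves the terminal alkene far faster than the terminal alkyne and unveils C3.

**Step 16**
Reactants: 28
Product: 29 ring A aldol (3-hydroxy, both C3 epimers; 19,10-lactone; 13-ketal)
Conditions: K2CO3, MeOH, 0 °C to rt
Reagents that add atoms: none
Why: intramolecular aldol addition of the lactone enolate (C4) to the aldehyde (6-enolexo-exo-trig) closes ring A; the bridged lactone can form only with C19 α, which fixes C4, and both C3 carbinol epimers converge in step 17.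

**Step 17**
Reactants: 29
Product: 30 2-ene (C2=C3)
Conditions: Burgess reagent (Et3N+SO2N−CO2Me), toluene, 80 °C
Reagents that add atoms: none
Why: Burgess dehydration is a syn-elimination through the sulfamate, and since only C2 carries β-hydrogens (C4 is quaternary) both epimers should give the same alkene.

**Step 18**
Reactants: 30
Product: 31 2β,3β-diol (13-ketal)
Conditions: OsO4 (5 mol %), N-methylmorpholine N-oxide, acetone–H2O, rt
Reagents that add atoms: osmium tetroxide, O=[Os](=O)(=O)=O; N-methylmorpholine N-oxide, C[N+]1([O-])CCOCC1; water, O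
Why: catalytic osmylation (Upjohn dihydroxylation) is a syn addition expected on the exo β-face of the bridged lactone, away from the O–C19 bridge, and the alkyne is far less reactive.

**Step 19**
Reactants: 31
Product: 32 13,16-seco precursor as its 7-methyl ester (C13 ketone, prop-2-ynyl on C8, 2β,3β-diol, 19,10-lactone)
Conditions: 2 M HCl, THF, rt
Reagents that add atoms: water, O
Why: acid hydrolysis of the dioxolane frees the C13 ketone while no acid-labile allylic carbinol is yet present.

**Step 20**
Reactants: 32
Product: 33 7-methyl ester of the target gibberellin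
Conditions: SmI2 (3 equiv), HMPA, t-BuOH, THF, −78 to 0 °C
Reagents that add atoms: none
Why: Electron transfer from divalent samarium to the C13 ketone gives a ketyl that adds to the nearer alkyne carbon C16 of the propargyl arm on C8 in a 5-exo-dig closure, forming C13–C16 and ring D; the closest known reaction type is the SmI2-mediated ketyl–alkyne reductive cyclisation to bridgehead allylic carbinols. The C17 vinyl radical is then reduced by a second equivalent of SmI2 and protonated by t-BuOH, so the alkene ends as the exocyclic C16=C17 methylene. The only new stereocentre, C13, is fixed by the tether, because the two-carbon bridge from quaternary C8 can span C8 and C13 only cis (1,3-diaxial on ring C). The step needs reduction of a single carbonyl and 5-exo rather than 6-endo attack: C13 is the only ketone (lactone and ester are not reduced under these conditions), and the 1,3 spacing of C13 and C8 puts only C16 within reach. The free diol and the lactone are spectators, and the acid-sensitive 13-hydroxy-16-methylene unit is formed under neutral conditions after every acidic step.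

**Step 21**
Reactants: 33
Product: 34 the target gibberellin (2β,3β,13-trihydroxy-20-norgibberell-16-ene-7,19-dioic acid 19,10-lactone)
Conditions: n-PrSLi, HMPA, rt; then cold dilute HCl to pH 3
Reagents that add atoms: none
Why: SN2 attack of the thiolate on the ester methyl group (nucleophilic demethylation) frees the C7 acid without hydroxide, so the tertiary-alkyl lactone, the retro-aldol-prone 3β-hydroxyl and the allylic carbinol should be left alone.

**Compound list**
1 | 2-bromo-5-methoxybenzoic acid | COc1ccc(Br)c(c1)C(=O)O | starting material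
2 | (S)-2-(methoxymethyl)pyrrolidine | COC[C@@H]1CCCN1 | starting material
3 | 2-bromo-5-methoxybenzoyl chloride (not isolated) | COc1ccc(Br)c(c1)C(Cl)=O | intermediate
4 | (S)-1-(2-bromo-5-methoxybenzoyl)-2-(methoxymethyl)pyrrolidine | COc1ccc(Br)c(c1)C(=O)N1CCC[C@H]1COC | intermediate
5 | ethylene oxide | C1CO1 | starting material
6 | arylmagnesium chloride from 4, MgCl in place of Br (not isolated) | COc1ccc([Mg]Cl)c(c1)C(=O)N1CCC[C@H]1COC | intermediate
7 | (S)-1-[2-(2-hydroxyethyl)-5-methoxybenzoyl]-2-(methoxymethyl)pyrrolidine | COc1ccc(CCO)c(c1)C(=O)N1CCC[C@H]1COC | intermediate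
8 | 3-bromo-1-(trimethylsilyl)prop-1-yne | C[Si](C)(C)C#CCBr | starting material
9 | dilithium salt: amide enolate of the 1,4-dihydroarene with side-chain alkoxide (not isolated) | [Li]OCCC1=CCC(OC)=CC1=C(O[Li])N1CCC[C@H]1COC | intermediate
10 | amide of 2 with (1S)-2-(2-hydroxyethyl)-5-methoxy-1-[3-(trimethylsilyl)prop-2-ynyl]cyclohexa-2,5-diene-1-carboxylic acid | C[Si](C)(C)C#CC[C@]1(C(=O)N2CCC[C@H]2COC)C=C(OC)CC=C1CCO | intermediate
11 | 2-(2-iodoethyl) analogue of 10 | C[Si](C)(C)C#CC[C@]1(C(=O)N2CCC[C@H]2COC)C=C(OC)CC=C1CCI | intermediate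
12 | 2-(2-lithioethyl) analogue of 10 (not isolated) | C[Si](C)(C)C#CC[C@]1(C(=O)N2CCC[C@H]2COC)C=C(OC)CC=C1CC[Li] | intermediate
13 | 6-methoxy-7a-[3-(trimethylsilyl)prop-2-ynyl]-2,3,5,7a-tetrahydro-1H-inden-1-one (C6 ketone, C8 as in 10) | C[Si](C)(C)C#CC[C@]12C=C(OC)CC=C1CCC2=O | intermediate
14 | potassium enolate of 13, C5=C6 (not isolated) | C[Si](C)(C)C#CC[C@]12C=C(OC)CC=C1CC=C2O[K] | intermediate
15 | enol triflate of 13 (C5=C6, OTf on C6) | C[Si](C)(C)C#CC[C@]12C=C(OC)CC=C1CC=C2OS(=O)(=O)C(F)(F)F | intermediate
16 | C6 methyl ester of the 5,9(11),13-triene (13-methoxy) | C[Si](C)(C)C#CC[C@]12C=C(OC)CC=C1CC=C2C(=O)OC | intermediate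
17 | 13-ketone with C9=C11 and C5=C6 double bonds (not isolated) | C[Si](C)(C)C#CC[C@]12CC(=O)CC=C1CC=C2C(=O)OC | intermediate
18 | cis-fused 13-oxo-11-ene, H9 β, C5=C6 ester | C[Si](C)(C)C#CC[C@]12CC(=O)C=C[C@H]1CC=C2C(=O)OC | intermediate
19 | 13-ketone with saturated ring C, H9 β, C5=C6 ester | C[Si](C)(C)C#CC[C@]12CC(=O)CC[C@H]1CC=C2C(=O)OC | intermediate
20 | 13,13-ethylenedioxy ketal of 19 | C[Si](C)(C)C#CC[C@]12CC3(OCCO3)CC[C@H]1CC=C2C(=O)OC | intermediate
21 | 10-oxo-5-ene 7-methyl ester, 13-ketal | C[Si](C)(C)C#CC[C@]12CC3(OCCO3)CC[C@H]1C(=O)C=C2C(=O)OC | intermediate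
22 | but-3-enylmagnesium bromide | C=CCC[Mg]Br | starting material
23 | tertiary alcohol, 10α-OH and 10β-but-3-enyl | C[Si](C)(C)C#CC[C@]12CC3(OCCO3)CC[C@H]1[C@](O)(CCC=C)C=C2C(=O)OC | intermediate
24 | propanoic anhydride | CCC(=O)OC(=O)CC | starting material
25 | 10α-propanoate of 23 | C[Si](C)(C)C#CC[C@]12CC3(OCCO3)CC[C@H]1[C@](OC(=O)CC)(CCC=C)C=C2C(=O)OC | intermediate
26 | silyl alkyne γ-lactone, epimers at C4 and C6 (not isolated) | C[Si](C)(C)C#CC[C@]23CC4(OCCO4)CC[C@H]2[C@@]1(CCC=C)OC(=O)C(C)[C@H]1C3C(=O)OC | intermediate
27 | γ-lactone: H5 β, 6β-CO2Me, C4–H (exo methyl), 10β-but-3-enyl, terminal alkyne, 13-ketal | C#CC[C@]23CC4(OCCO4)CC[C@H]2[C@@]1(CCC=C)OC(=O)[C@H](C)[C@H]1[C@@H]3C(=O)OC | intermediate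
28 | C3 aldehyde (10β-CH2CH2CHO), otherwise as 27 | C#CC[C@]23CC4(OCCO4)CC[C@H]2[C@@]1(CCC=O)OC(=O)[C@H](C)[C@H]1[C@@H]3C(=O)OC | intermediate
29 | ring A aldol, 3-hydroxy (both C3 epimers), 19,10-lactone, 13-ketal | C#CC[C@]23CC4(OCCO4)CC[C@H]2[C@@]12CCC(O)[C@@](C)(C(=O)O1)[C@H]2[C@@H]3C(=O)OC | intermediate
30 | 2-ene of the A/B/C lactone, 13-ketal | C#CC[C@]23CC4(OCCO4)CC[C@H]2[C@@]12CC=C[C@@](C)(C(=O)O1)[C@H]2[C@@H]3C(=O)OC | intermediate
31 | 2β,3β-diol, 13-ketal | C#CC[C@]23CC4(OCCO4)CC[C@H]2[C@@]12C[C@H](O)[C@H](O)[C@@](C)(C(=O)O1)[C@H]2[C@@H]3C(=O)OC | intermediate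
32 | 13,16-seco precursor as its 7-methyl ester: C13 ketone, prop-2-ynyl on C8, 2β,3β-diol, 19,10-lactone | C#CC[C@]23CC(=O)CC[C@H]2[C@@]12C[C@H](O)[C@H](O)[C@@](C)(C(=O)O1)[C@H]2[C@@H]3C(=O)OC | intermediate
33 | 7-methyl ester of the target gibberellin | C=C1C[C@]23C[C@@]1(O)CC[C@H]2[C@@]12C[C@H](O)[C@H](O)[C@@](C)(C(=O)O1)[C@H]2[C@@H]3C(=O)OC | intermediate
34 | target gibberellin: 2β,3β,13-trihydroxy-20-norgibberell-16-ene-7,19-dioic acid 19,10-lactone | C=C1C[C@]23C[C@@]1(O)CC[C@H]2[C@@]12C[C@H](O)[C@H](O)[C@@](C)(C(=O)O1)[C@H]2[C@@H]3C(=O)O | target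

**Totals and risks**
Total step count: 21. Longest linear sequence: 21 steps (from 1).

Step 14 (Michael lactonisation). Ring closure through an endocyclic ester enolate may be slower than proton transfer or ester-enolate Claisen rearrangement of the allylic propanoate. The fallback sets out from 21. Conjugate reduction of C5=C6 with [(Ph3P)CuH]6 should give the saturated keto ester F1 (6β-ester after equilibration). Alkylation of the kinetic C10-ketone enolate (LiN(i-Pr)2, THF, −78 °C) at C5 with methyl 2-(trifluoromethylsulfonyloxy)propanoate, trans to the ester, should give the keto diester F2. CeCl3-mediated addition of 22 to C10, anti to both neighbouring substituents, then lets the tertiary alkoxide close the γ-lactone on the propanoate ester. The fallback comes back at 26, which methoxide converts into 27 as in step 14.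

Step 11 (allylic oxidation). Oxidation of a deactivated allylic position may stall or spread to the propargylic CH2. The fallback sets out from 20. γ-Deprotonation with LiN(i-Pr)2 and O-silylation with Me3SiCl should give the silyl ketene acetal F3. Vinylogous Rubottom oxidation (mCPBA, NaHCO3) at the distal C5=C10 bond should give the γ-hydroxy enoate F4. Dess–Martin oxidation of F4 comes back at 21.

Step 17 (dehydration). Elimination may be slow for one carbinol epimer or give way to retro-aldol opening on heating. The fallback sets out from 29. Dess–Martin oxidation of both epimers should give the 3-ketone F5. Enolisation, possible only towards C2, with KN(SiMe3)2 and trapping with PhNTf2 should give the enol triflate F6. Reduction with Pd(OAc)2/PPh3 and HCO2H–Bu3N comes back at 30.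

**Further compounds**
F1 | step 14 | saturated keto ester (10-oxo, 6β-CO2Me, 13-ketal) | C[Si](C)(C)C#CC[C@]12CC3(OCCO3)CC[C@H]1C(=O)C[C@@H]2C(=O)OC
F2 | step 14 | keto diester, C5 alkylated trans to the C6 ester (C4 epimers) | C[Si](C)(C)C#CC[C@]12CC3(OCCO3)CC[C@H]1C(=O)[C@@H](C(C)C(=O)OC)[C@@H]2C(=O)OC
F3 | step 11 | silyl ketene acetal of 20 (C5=C10 and C6=C7) | C[Si](C)(C)C#CC[C@]12CC3(OCCO3)CC[C@H]1C=CC2=C(OC)O[Si](C)(C)C
F4 | step 11 | 10-hydroxy-5-ene 7-methyl ester | C[Si](C)(C)C#CC[C@]12CC3(OCCO3)CC[C@H]1C(O)C=C2C(=O)OC
F5 | step 17 | 3-ketone of 29 | C#CC[C@]23CC4(OCCO4)CC[C@H]2[C@@]12CCC(=O)[C@@](C)(C(=O)O1)[C@H]2[C@@H]3C(=O)OC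
F6 | step 17 | 2-en-3-yl triflate | C#CC[C@]23CC4(OCCO4)CC[C@H]2[C@@]12CC=C(OS(=O)(=O)C(F)(F)F)[C@@](C)(C(=O)O1)[C@H]2[C@@H]3C(=O)OC
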